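**Plan**

- Target 21 is (2S)-5,7-dihydroxy-8-prenyl-4'-(prenyloxy)flavanone. The retrosynthesis first steps back the two MOM acetals and the C4 carbonyl, then cuts the O1–C8a aryl ether bond of ring C, then C3–C4 (aldol), and last the C8–allyl bond (Claisen) and the two prenyl units.
- Enabling feature: O1 joins aromatic C8a of ring A to the benzylic stereocentre C2. The C2–O1 bond ionises and opens by retro-oxa-Michael reaction easily, but O1–C8a is an aryl–oxygen bond that palladium can forge from a C8a triflate and the free C2 carbinol with no bond to C2 made or broken.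
- Forward: bought ring A is bis-MOM protected, O-allylated, rearranged so the allyl sits at the future C8 beside the phenol that becomes O1, converted to prenyl and triflated. The chain is joined by aldol addition of the ring B ketone enolate, C4–OH is silylated, the C2 ketone is reduced, and ring C is closed last.
- Stereochemistry: the only stereocentre, C2, comes from catalyst-controlled transfer hydrogenation with RuCl(p-cymene)[(S,S)-TsDPEN] and is carried with retention. The C4 carbinol is an epimer mixture that the later oxidation erases.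
- End game: desilylation, oxidation of C4 to the ketone, mild acidic MOM removal.

Key step: step 10

Remark: flavan numbering (O1, C2–C4, C4a, C5–C8, C8a, primed locants on ring B) is used for all intermediates; prenyl means 3-methylbut-2-en-1-yl; compounds 15 and 16 are racemic and 17–19 are taken through as mixtures of C4 epimers, since step 12 removes that centre.

**Route**

Step 1
Reactants: 1 2,4,6-trihydroxybenzaldehyde
Product: 2 2-hydroxy-4,6-bis(methoxymethoxy)benzaldehyde
Conditions: MOMCl (2.2 equiv), i-Pr2NEt, CH2Cl2, 0 °C to rt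
Reagents that add atoms: methoxymethyl chloride (MOMCl), COCCl
Why: Base-mediated O-alkylation (MOM acetal protection) should take the 4-OH and one ortho OH, while the last ortho OH stays free because it is locked in a hydrogen bond to the formyl oxygen, as is usual for phloroglucinol aldehydes and ketones.

Step 2
Reactants: 2 2-hydroxy-4,6-bis(methoxymethoxy)benzaldehyde; 3 allyl bromide
Product: 4 2-(allyloxy)-4,6-bis(methoxymethoxy)benzaldehyde
Conditions: K2CO3, DMF, 60 °C
Reagents that add atoms: none
Why: Williamson ether synthesis; in warm DMF the carbonate breaks the chelate and the phenoxide is alkylated by the allylic bromide in an SN2 reaction.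

Step 3
Reactants: 4 2-(allyloxy)-4,6-bis(methoxymethoxy)benzaldehyde
Product: 6 3-allyl-2-hydroxy-4,6-bis(methoxymethoxy)benzaldehyde, via Claisen dienone 5 (not isolated)
Conditions: PhNEt2, 195 °C, sealed tube
Reagents that add atoms: none
Why: Aromatic Claisen rearrangement; the [3,3] shift can end productively only at C3, the single unsubstituted ortho position, and enolisation of dienone 5 returns the phenol next to the new allyl group (the later C8a–O/C8 pair), the basic solvent sparing the MOM acetals.

Step 4
Reactants: 6 3-allyl-2-hydroxy-4,6-bis(methoxymethoxy)benzaldehyde; 7 2-methyl-2-butene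
Product: 8 2-hydroxy-4,6-bis(methoxymethoxy)-3-prenylbenzaldehyde
Conditions: second-generation Grubbs catalyst RuCl2(=CHPh)(PCy3)(H2IMes) (3 mol %), 7 (large excess), CH2Cl2, 40 °C
Reagents that add atoms: none
Why: Olefin cross-metathesis; the terminal alkene should exchange its methylene for the isopropylidene unit of the excess trisubstituted partner with loss of propene, the ruthenium carbene tolerating the free phenol and the aldehyde.

Step 5
Reactants: 8 2-hydroxy-4,6-bis(methoxymethoxy)-3-prenylbenzaldehyde
Product: 9 2-formyl-3,5-bis(methoxymethoxy)-6-prenylphenyl trifluoromethanesulfonate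
Conditions: Tf2O, pyridine, CH2Cl2, −10 to 0 °C
Reagents that add atoms: trifluoromethanesulfonic anhydride (Tf2O), O=S(=O)(OS(=O)(=O)C(F)(F)F)C(F)(F)F
Why: O-Sulfonylation of a phenol; Tf2O/pyridine triflates even hydrogen-bonded, doubly ortho-substituted phenols at low temperature and should leave the aldehyde, the alkene and the MOM acetals untouched.

Step 6
Reactants: 10 4'-hydroxyacetophenone; 11 prenyl bromide
Product: 12 4'-(prenyloxy)acetophenone
Conditions: K2CO3, acetone, reflux
Reagents that add atoms: none
Why: Williamson ether synthesis of a para-acylphenoxide with a primary allylic bromide, O-alkylation by SN2 being strongly preferred in acetone.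

Step 7
Reactants: 12 4'-(prenyloxy)acetophenone; 9 2-formyl-3,5-bis(methoxymethoxy)-6-prenylphenyl trifluoromethanesulfonate
Product: 15 2-{1-hydroxy-3-oxo-3-[4-(prenyloxy)phenyl]propyl}-3,5-bis(methoxymethoxy)-6-prenylphenyl trifluoromethanesulfonate (racemic), via lithium enolate 13 (not isolated), via lithium aldolate 14 (not isolated)
Conditions: LiN(i-Pr)2, THF, −78 °C; then 9, −78 °C; AcOH quench at −78 °C
Reagents that add atoms: none
Why: Directed crossed aldol addition; the preformed lithium enolate should add to the non-enolisable, triflate-activated aldehyde, protonation before warming avoids retro-aldol cleavage, dehydration and sulfonyl transfer, and the new C4 carbinol centre is formed without control because step 12 removes it.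

Step 8
Reactants: 15 2-{1-hydroxy-3-oxo-3-[4-(prenyloxy)phenyl]propyl}-3,5-bis(methoxymethoxy)-6-prenylphenyl trifluoromethanesulfonate
Product: 16 2-{1-(tert-butyldimethylsilyloxy)-3-oxo-3-[4-(prenyloxy)phenyl]propyl}-3,5-bis(methoxymethoxy)-6-prenylphenyl trifluoromethanesulfonate (racemic)
Conditions: TBSOTf, 2,6-lutidine, CH2Cl2, −78 to −40 °C
Reagents that add atoms: tert-butyldimethylsilyl trifluoromethanesulfonate (TBSOTf), CC(C)(C)[Si](C)(C)OS(=O)(=O)C(F)(F)F
Why: Silylation of an alcohol with a silyl triflate and a hindered pyridine base; the reactive silylating agent should cap the hindered benzylic hydroxyl at low temperature before the β-hydroxy ketone can fragment, and the MOM acetals tolerate these conditions.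

Step 9
Reactants: 16 2-{1-(tert-butyldimethylsilyloxy)-3-oxo-3-[4-(prenyloxy)phenyl]propyl}-3,5-bis(methoxymethoxy)-6-prenylphenyl trifluoromethanesulfonate
Product: 17 2-{(3S)-1-(tert-butyldimethylsilyloxy)-3-hydroxy-3-[4-(prenyloxy)phenyl]propyl}-3,5-bis(methoxymethoxy)-6-prenylphenyl trifluoromethanesulfonate (both C1 epimers of the chain)
Conditions: RuCl(p-cymene)[(S,S)-TsDPEN] (3 mol %), HCO2H/Et3N (5:2), EtOAc, 35 °C
Reagents that add atoms: none
Why: Noyori–Ikariya asymmetric transfer hydrogenation; the (S,S)-configured ruthenium hydride/amine pair delivers H−/H+ through a six-membered transition state with the aryl group under the η6-arene, which for aryl alkyl ketones gives the (S)-carbinol under catalyst control irrespective of the remote C4 centre, and formic acid makes reduction of this electron-rich ketone irreversible.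

Step 10
Reactants: 17 2-{(3S)-1-(tert-butyldimethylsilyloxy)-3-hydroxy-3-[4-(prenyloxy)phenyl]propyl}-3,5-bis(methoxymethoxy)-6-prenylphenyl trifluoromethanesulfonate
Product: 18 (2S)-4-(tert-butyldimethylsilyloxy)-5,7-bis(methoxymethoxy)-8-prenyl-4'-(prenyloxy)flavan (both C4 epimers)
Conditions: Pd(OAc)2 (5 mol %), 2-(di-tert-butylphosphino)-1,1'-binaphthyl (7 mol %), Cs2CO3 (1.5 equiv), toluene, 80 °C
Reagents that add atoms: none
Why: Pd(OAc)2 is reduced in the flask to zerovalent palladium, which inserts into the C8a–OTf bond; Cs2CO3 deprotonates the bound C2 carbinol, and C(sp2)–O reductive elimination from the seven-membered oxapalladacycle forms O1–C8a. The closest known reaction type is the palladium-catalysed intramolecular etherification of aryl halides and sulfonates with tethered secondary alcohols that gives chromans. Ring C closes as a six-membered ring in a 6-exo sense, the breaking C8a–OTf bond lying outside the new ring. No stereocentre is created: C2 keeps its (S) configuration because none of its bonds is made or broken, and both C4 epimers should cyclise. The step needs chemoselectivity for reductive elimination over β-hydride elimination of the benzylic alkoxide and over S–O cleavage of the triflate; the bulky electron-rich di-tert-butylbiarylphosphine, the intramolecular six-ring geometry and the weak, poorly soluble base secure this, while the C4 silyl ether shuts off retro-aldol and β-elimination channels.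

Step 11
Reactants: 18 (2S)-4-(tert-butyldimethylsilyloxy)-5,7-bis(methoxymethoxy)-8-prenyl-4'-(prenyloxy)flavan
Product: 19 (2S)-5,7-bis(methoxymethoxy)-8-prenyl-4'-(prenyloxy)flavan-4-ol (both C4 epimers)
Conditions: n-Bu4NF, THF, 0 °C to rt
Reagents that add atoms: none
Why: Fluoride-induced Si–O cleavage driven by the strong Si–F bond; the flavan has no carbonyl group, so the basic fluoride cannot open ring C or disturb C2.

Step 12
Reactants: 19 (2S)-5,7-bis(methoxymethoxy)-8-prenyl-4'-(prenyloxy)flavan-4-ol
Product: 20 (2S)-5,7-bis(methoxymethoxy)-8-prenyl-4'-(prenyloxy)flavanone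
Conditions: n-Pr4N[RuO4] (5 mol %), NMO, 4 Å molecular sieves, CH2Cl2, rt
Reagents that add atoms: none
Why: Ley–Griffith oxidation; catalytic perruthenate with NMO as terminal oxidant should convert the secondary benzylic alcohol of both epimers into the C4 ketone under near-neutral conditions that spare the alkenes, the acetals and the base-sensitive C2 centre.

Step 13
Reactants: 20 (2S)-5,7-bis(methoxymethoxy)-8-prenyl-4'-(prenyloxy)flavanone
Product: 21 (2S)-5,7-dihydroxy-8-prenyl-4'-(prenyloxy)flavanone
Conditions: HCl (1 M in MeOH), THF, 25–35 °C, stopped as soon as both acetals are gone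
Reagents that add atoms: none
Why: Acid-catalysed acetal cleavage (transacetalisation to dimethoxymethane); ionisation of MOM groups to the methoxymethyl cation should be much faster than ionisation of the aryl prenyl ether or protonation of the trisubstituted alkenes in dilute acid near room temperature, and acid does not trigger the enolate-driven ring opening that would racemise C2.

**Compound list**

1 | 2,4,6-trihydroxybenzaldehyde | O=Cc1c(O)cc(O)cc1O | starting material
2 | 2-hydroxy-4,6-bis(methoxymethoxy)benzaldehyde | O=Cc1c(O)cc(OCOC)cc1OCOC | intermediate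
3 | allyl bromide | C=CCBr | starting material
4 | 2-(allyloxy)-4,6-bis(methoxymethoxy)benzaldehyde | O=Cc1c(OCC=C)cc(OCOC)cc1OCOC | intermediate
5 | 5-allyl-2,4-bis(methoxymethoxy)-6-oxocyclohexa-1,3-diene-1-carbaldehyde (Claisen dienone, racemic, not isolated) | O=CC1=C(OCOC)C=C(OCOC)C(CC=C)C1=O | intermediate
6 | 3-allyl-2-hydroxy-4,6-bis(methoxymethoxy)benzaldehyde | O=Cc1c(O)c(CC=C)c(OCOC)cc1OCOC | intermediate
7 | 2-methyl-2-butene | CC=C(C)C | starting material
8 | 2-hydroxy-4,6-bis(methoxymethoxy)-3-(3-methylbut-2-en-1-yl)benzaldehyde | O=Cc1c(O)c(CC=C(C)C)c(OCOC)cc1OCOC | intermediate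
9 | 2-formyl-3,5-bis(methoxymethoxy)-6-(3-methylbut-2-en-1-yl)phenyl trifluoromethanesulfonate | O=Cc1c(OS(=O)(=O)C(F)(F)F)c(CC=C(C)C)c(OCOC)cc1OCOC | intermediate
10 | 4'-hydroxyacetophenone | CC(=O)c1ccc(O)cc1 | starting material
11 | prenyl bromide (1-bromo-3-methylbut-2-ene) | CC(C)=CCBr | starting material
12 | 4'-(prenyloxy)acetophenone | CC(=O)c1ccc(OCC=C(C)C)cc1 | intermediate
13 | lithium 1-[4-(prenyloxy)phenyl]ethen-1-olate (not isolated) | [Li]OC(=C)c1ccc(OCC=C(C)C)cc1 | intermediate
14 | lithium aldolate of 15 (racemic, not isolated) | CC(C)=CCOc1ccc(C(=O)CC(O[Li])c2c(OCOC)cc(OCOC)c(CC=C(C)C)c2OS(=O)(=O)C(F)(F)F)cc1 | intermediate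
15 | 2-{1-hydroxy-3-oxo-3-[4-(prenyloxy)phenyl]propyl}-3,5-bis(methoxymethoxy)-6-prenylphenyl trifluoromethanesulfonate (racemic) | CC(C)=CCOc1ccc(C(=O)CC(O)c2c(OCOC)cc(OCOC)c(CC=C(C)C)c2OS(=O)(=O)C(F)(F)F)cc1 | intermediate
16 | 2-{1-(tert-butyldimethylsilyloxy)-3-oxo-3-[4-(prenyloxy)phenyl]propyl}-3,5-bis(methoxymethoxy)-6-prenylphenyl trifluoromethanesulfonate (racemic) | CC(C)=CCOc1ccc(C(=O)CC(O[Si](C)(C)C(C)(C)C)c2c(OCOC)cc(OCOC)c(CC=C(C)C)c2OS(=O)(=O)C(F)(F)F)cc1 | intermediate
17 | 2-{(3S)-1-(tert-butyldimethylsilyloxy)-3-hydroxy-3-[4-(prenyloxy)phenyl]propyl}-3,5-bis(methoxymethoxy)-6-prenylphenyl trifluoromethanesulfonate (both C1 epimers of the chain) | CC(C)=CCOc1ccc([C@@H](O)CC(O[Si](C)(C)C(C)(C)C)c2c(OCOC)cc(OCOC)c(CC=C(C)C)c2OS(=O)(=O)C(F)(F)F)cc1 | intermediate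
18 | (2S)-4-(tert-butyldimethylsilyloxy)-5,7-bis(methoxymethoxy)-8-prenyl-4'-(prenyloxy)flavan (both C4 epimers) | CC(C)=CCOc1ccc([C@@H]2CC(O[Si](C)(C)C(C)(C)C)c3c(OCOC)cc(OCOC)c(CC=C(C)C)c3O2)cc1 | intermediate
19 | (2S)-5,7-bis(methoxymethoxy)-8-prenyl-4'-(prenyloxy)flavan-4-ol (both C4 epimers) | CC(C)=CCOc1ccc([C@@H]2CC(O)c3c(OCOC)cc(OCOC)c(CC=C(C)C)c3O2)cc1 | intermediate
20 | (2S)-5,7-bis(methoxymethoxy)-8-prenyl-4'-(prenyloxy)flavanone | CC(C)=CCOc1ccc([C@@H]2CC(=O)c3c(OCOC)cc(OCOC)c(CC=C(C)C)c3O2)cc1 | intermediate
21 | (2S)-5,7-dihydroxy-8-prenyl-4'-(prenyloxy)flavanone (CNP0558191.1) | CC(C)=CCOc1ccc([C@@H]2CC(=O)c3c(O)cc(O)c(CC=C(C)C)c3O2)cc1 | target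

**Step count**

Total steps: 13. Longest linear sequence: 12 steps (1 to 21 through steps 1–5 and 7–13); step 6 is the one-step side branch.

**Steps most likely to fail**

1. Step 10. Oxidative addition at the doubly ortho-substituted, electron-rich C8a–OTf bond may be slow. That would let base-induced S–O cleavage of the triflate, β-hydride elimination from the palladium alkoxide (returning the C2 ketone and a hydrodetriflated arene) or ionisation of the allylic aryl ether by zerovalent palladium compete.
   Fallback: ring C is closed at the other C–O bond with inversion. Setting out from ketone 16, transfer hydrogenation with the enantiomeric catalyst RuCl(p-cymene)[(R,R)-TsDPEN] in HCO2H/Et3N should give the (3R)-carbinol triflate F1. Et4NOH in aqueous dioxane at rt should cleave the S–O bond of the aryl triflate to the (3R)-hydroxy phenol F2. Mitsunobu cyclisation (PPh3, DIAD, THF, 0 °C) then forms O1–C2 by SN2 displacement with inversion and rejoins the route at flavan 18. Partial ionisation at the p-alkoxybenzylic carbon could erode the enantiomeric purity, which is why this is the reserve and not the main route.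

2. Step 13. The acid may ionise the 4'-O-prenyl ether, add methanol to or cyclise the C8 prenyl group onto O7, or cause partial racemisation through ring opening before the less reactive 7-O-MOM group is gone.
   Fallback: Brønsted acid is avoided by a protecting-group exchange. Setting out from 20, TESOTf and 2,2'-bipyridyl in CH2Cl2 at 0 °C should convert both aryl MOM ethers directly into aryl silyl ethers, giving the 5,7-bis(triethylsilyl) ether F3. Et3N·3HF in THF at 0 °C then removes the silyl groups and arrives at target 21.

3. Step 7. The hindered lithium aldolate may revert by retro-aldol fragmentation, dehydrate to the enone, or take over the triflyl group from the neighbouring aryl oxygen.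
   Fallback: the C3–C4 bond is made under Lewis acid control with no free alkoxide. Setting out from ketone 12, TMSOTf and Et3N in CH2Cl2 at 0 °C should give the trimethylsilyl enol ether F4. Mukaiyama aldol addition of F4 to aldehyde 9 with BF3·OEt2 in CH2Cl2 at −78 °C, followed by aqueous NaHCO3 work-up, comes back to the route at aldol 15.

**Further compounds**

F1 | step 10 | 2-{(3R)-1-(tert-butyldimethylsilyloxy)-3-hydroxy-3-[4-(prenyloxy)phenyl]propyl}-3,5-bis(methoxymethoxy)-6-prenylphenyl trifluoromethanesulfonate | CC(C)=CCOc1ccc([C@H](O)CC(O[Si](C)(C)C(C)(C)C)c2c(OCOC)cc(OCOC)c(CC=C(C)C)c2OS(=O)(=O)C(F)(F)F)cc1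
F2 | step 10 | 2-{(3R)-1-(tert-butyldimethylsilyloxy)-3-hydroxy-3-[4-(prenyloxy)phenyl]propyl}-3,5-bis(methoxymethoxy)-6-prenylphenol | CC(C)=CCOc1ccc([C@H](O)CC(O[Si](C)(C)C(C)(C)C)c2c(OCOC)cc(OCOC)c(CC=C(C)C)c2O)cc1
F3 | step 13 | (2S)-5,7-bis(triethylsilyloxy)-8-prenyl-4'-(prenyloxy)flavanone | CC(C)=CCOc1ccc([C@@H]2CC(=O)c3c(O[Si](CC)(CC)CC)cc(O[Si](CC)(CC)CC)c(CC=C(C)C)c3O2)cc1
F4 | step 7 | trimethyl({1-[4-(prenyloxy)phenyl]ethenyl}oxy)silane | C=C(O[Si](C)(C)C)c1ccc(OCC=C(C)C)cc1
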